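**Assumption (one line):** I read the SMILES as a 2‑(3,4‑dihydroxyphenyl)‑tetrahydrofuran that is 2,3‑trans and 3,4‑cis, with the guaiacyl carbinol (7R) on C‑4 of the ring.

## Retrosynthesis
1. The target comes from global deprotection of the tri‑O‑benzyl, C7'‑O‑TBDPS tetrahydrofuran **11**.
2. The THF ring (C7–O–C9') is formed last, by acid‑promoted cyclodehydration of a benzylic alcohol onto a primary alcohol. The C7 stereocentre is set in this step (Ar trans to the cis‑3,4 substituents).
3. The 2,3‑trans lactone **9** is reduced to the diol. **9** comes from the aldol of the lactone enolate of **7** with ArCHO, which adds trans to the β‑substituent; a trans lactone corresponds to the cis‑3,4 THF.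
4. Lactone **7** (γ‑butyrolactone ring formed first) comes from the Evans anti‑aldol adduct of imide **3** with aldehyde **4**, which sets C8' and C7'. Imide **3** is made from auxiliary **1** and acid chloride **2**.
5. Ring order: the γ‑butyrolactone is made first, then the THF.

## Route

**Step 1**
Reactants: **1** (R)‑4‑benzyloxazolidin‑2‑one; **2** methyl 4‑chloro‑4‑oxobutanoate
Product: **3** methyl 4‑[(4R)‑4‑benzyl‑2‑oxo‑oxazolidin‑3‑yl]‑4‑oxobutanoate
Conditions: n‑BuLi, THF, −78 °C; then **2**, −78 → 0 °C
Reagents that add atoms: none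
Why: N‑acylation of the lithiated oxazolidinone gives the chiral imide; no new stereocentre is formed.

**Step 2**
Reactants: **3**; **4** 4‑(benzyloxy)‑3‑methoxybenzaldehyde
Product: **5** methyl (3S,4R)‑3‑{[(4R)‑4‑benzyl‑2‑oxo‑oxazolidin‑3‑yl]carbonyl}‑4‑[4‑(benzyloxy)‑3‑methoxyphenyl]‑4‑hydroxybutanoate
Conditions: MgCl2 (10 mol %), Et3N, TMSCl, EtOAc, rt, 2 d; then TFA, MeOH, 0 °C → rt
Reagents that add atoms: TMSCl (C[Si](C)(C)Cl) silylates the alkoxide transiently; the TMS group is removed by TFA/MeOH, so none remains.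
Why: This is the Mg‑catalysed Evans anti‑aldol of the imide enolate (the imide is more acidic than the ester). C8' is set by the (R)‑benzyl auxiliary and C7' comes out anti, giving (8'R,7'R) in the final numbering. I assume the Mg‑chelated Z‑enolate face selectivity; if the opposite sense is observed, use the (S)‑auxiliary.

**Step 3**
Reactants: **5**
Product: **6** the C7'‑O‑TBDPS ether of **5**
Conditions: TBDPSCl, imidazole, DMAP, DMF, 40 °C
Reagents that add atoms: TBDPSCl, CC(C)(C)[Si](Cl)(c1ccccc1)c1ccccc1
Why: Silyl protection of the secondary benzylic alcohol. TBDPS survives the hydride, base and mild‑acid steps below and does not ionise in step 7; no stereocentre changes.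

**Step 4**
Reactants: **6**
Product: **7** (4R)‑4‑{(R)‑[4‑(benzyloxy)‑3‑methoxyphenyl][(tert‑butyldiphenylsilyl)oxy]methyl}oxolan‑2‑one
Conditions: NaBH4, THF/H2O, 0 °C; then cat. p‑TsOH, PhMe, 50 °C (same pot)
Reagents that add atoms: none
Why: NaBH4 cleaves the N‑acyl oxazolidinone to the primary alcohol in preference to the methyl ester, and the auxiliary is recovered as **1**. The alcohol then lactonises onto the ester (5‑exo acyl substitution). C8' and C7' are untouched.

**Step 5**
Reactants: **7**; **8** 3,4‑bis(benzyloxy)benzaldehyde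
Product: **9** (3S,4R)‑3‑{[3,4‑bis(benzyloxy)phenyl](hydroxy)methyl}‑4‑{(R)‑aryl(OTBDPS)methyl}oxolan‑2‑one (C7 epimeric mixture)
Conditions: LiHMDS, THF, −78 °C, 1 h; then **8**, −78 °C, 2 h; cold sat. NH4Cl quench
Reagents that add atoms: none
Why: This is a lactone‑enolate aldol. The aldehyde approaches anti to the large C4 substituent, which sets C8 trans to C8'. The C7 carbinol forms as an epimer mixture that is converged in step 7.

**Step 6**
Reactants: **9**
Product: **10** (2R,3R)‑2‑{(R)‑aryl(OTBDPS)methyl}‑3‑{[3,4‑bis(benzyloxy)phenyl](hydroxy)methyl}butane‑1,4‑diol (C7 mixture)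
Conditions: LiAlH4, THF, −20 → 0 °C; Fieser work‑up
Reagents that add atoms: none (hydride only)
Why: Lactone reduction to the two primary alcohols; Bn and TBDPS ethers are inert and no stereocentre is touched.

**Step 7**
Reactants: **10**
Product: **11** {(2S,3R,4R)‑2‑[3,4‑bis(benzyloxy)phenyl]‑4‑[(R)‑aryl(OTBDPS)methyl]oxolan‑3‑yl}methanol
Conditions: CSA (10 mol %), CH2Cl2, 4 Å MS, 0 °C → rt
Reagents that add atoms: none (loses H2O)
Why: This is acid‑catalysed benzylic etherification (5‑exo). The electron‑rich C7 cation is captured by C9'‑OH, and both C7 epimers converge on the same cation. The cis‑3,4 substituents block one face, so Ar ends up trans to both (7S). C9‑OH cannot close a 4‑ring, and the silyl ether at C7' does not ionise.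

**Step 8**
Reactants: **11**
Product: **12** the tri‑O‑benzyl THF with free C7'‑OH
Conditions: TBAF, THF, 0 °C → rt
Reagents that add atoms: none (Si is lost)
Why: Fluoride desilylation with retention at C7'.

**Step 9**
Reactants: **12**
Product: **13** (R)‑(4‑hydroxy‑3‑methoxyphenyl)[(3R,4R,5S)‑5‑(3,4‑dihydroxyphenyl)‑4‑(hydroxymethyl)oxolan‑3‑yl]methanol
Conditions: H2 (1 atm), 10 % Pd/C, EtOAc/MeOH 1:1, rt, short reaction time
Reagents that add atoms: none (H2 only)
Why: Hydrogenolysis of the three O‑benzyl ethers releases the catechol and the guaiacol phenol; all four stereocentres are unaffected.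

## Compound list
1 | (R)‑4‑benzyloxazolidin‑2‑one | O=C1OC[C@@H](Cc2ccccc2)N1 | starting material
2 | methyl 4‑chloro‑4‑oxobutanoate | COC(=O)CCC(Cl)=O | starting material
3 | imide | COC(=O)CCC(=O)N1C(=O)OC[C@H]1Cc1ccccc1 | intermediate
4 | 4‑(benzyloxy)‑3‑methoxybenzaldehyde | COc1cc(C=O)ccc1OCc1ccccc1 | starting material
5 | anti‑aldol adduct | COc1cc([C@H](O)[C@H](CC(=O)OC)C(=O)N2C(=O)OC[C@H]2Cc2ccccc2)ccc1OCc1ccccc1 | intermediate
6 | TBDPS ether | COc1cc([C@H](O[Si](c2ccccc2)(c2ccccc2)C(C)(C)C)[C@H](CC(=O)OC)C(=O)N2C(=O)OC[C@H]2Cc2ccccc2)ccc1OCc1ccccc1 | intermediate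
7 | lactone | COc1cc([C@H](O[Si](c2ccccc2)(c2ccccc2)C(C)(C)C)[C@H]2COC(=O)C2)ccc1OCc1ccccc1 | intermediate
8 | 3,4‑bis(benzyloxy)benzaldehyde | O=Cc1ccc(OCc2ccccc2)c(OCc2ccccc2)c1 | starting material
9 | aldol lactone (C7 unspecified) | COc1cc([C@H](O[Si](c2ccccc2)(c2ccccc2)C(C)(C)C)[C@H]2COC(=O)[C@@H]2C(O)c2ccc(OCc3ccccc3)c(OCc3ccccc3)c2)ccc1OCc1ccccc1 | intermediate
10 | diol (C7 unspecified) | COc1cc([C@H](O[Si](c2ccccc2)(c2ccccc2)C(C)(C)C)[C@@H](CO)[C@H](CO)C(O)c2ccc(OCc3ccccc3)c(OCc3ccccc3)c2)ccc1OCc1ccccc1 | intermediate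
11 | THF silyl ether | COc1cc([C@H](O[Si](c2ccccc2)(c2ccccc2)C(C)(C)C)[C@H]2CO[C@H](c3ccc(OCc4ccccc4)c(OCc4ccccc4)c3)[C@H]2CO)ccc1OCc1ccccc1 | intermediate
12 | tri‑O‑benzyl THF alcohol | COc1cc([C@H](O)[C@H]2CO[C@H](c3ccc(OCc4ccccc4)c(OCc4ccccc4)c3)[C@H]2CO)ccc1OCc1ccccc1 | intermediate
13 | (R)‑(4‑hydroxy‑3‑methoxyphenyl)[(3R,4R,5S)‑5‑(3,4‑dihydroxyphenyl)‑4‑(hydroxymethyl)oxolan‑3‑yl]methanol | COc1cc([C@H](O)[C@H]2CO[C@H](c3ccc(O)c(O)c3)[C@H]2CO)ccc1O | target

**Total steps: 9. Longest linear sequence: 9.**

## Three steps most likely to fail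
1. **Step 2 (anti‑aldol).** The acyl chain carries an ester, and the absolute sense of the Mg‑mediated anti‑aldol is assumed from the chelated‑enolate model. Fallback: change the approach to C‑aroylation of the imide enolate, followed by Ru‑TsDPEN transfer hydrogenation with dynamic kinetic resolution of the β‑keto imide, so that catalyst control sets C7' and C8'.
2. **Step 5 (lactone aldol).** This step risks retro‑aldol, low yield and poor C8 control next to a bulky β‑substituent. Fallback: install C7 as an aryl ketone (C‑acylation of the lactone enolate with ArCOCl), then use Ru‑catalysed transfer hydrogenation with dynamic kinetic resolution, so the carbinol and ring relationship come from catalyst control.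
3. **Step 7 (cyclodehydration).** It could give ionisation at C7', diyl‑THF by‑products or partial desilylation. Fallback: change the approach to an SN2 closure. Open lactone **9** as its Weinreb amide, selectively mesylate the primary C9'‑OH, and close with NaH onto the C7 alkoxide.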